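The cycloheptene holds the C9 oxygen and the C7 carbon branch 1,3 across C8, with quaternary C4 next to C5: the signature of a cyclohepta-1,4-diene made by ring expansion of a divinylcyclopropane (locants: C1 isopropyl carbinol, C2, C3, C4 methyl-bearing fusion carbon, C5 to C9 around the seven-membered ring, C10 fusion CH). The route rests on one catalyst-controlled formal (4+3) union of an acyclic 2-siloxydiene, already carrying the isopropyl ketone chain, with a vinyldiazoacetate. That single operation forms C7-C8 and C4-C5, closes the seven-membered ring, sets C4 and leaves a C9=C10 enol silane, which then closes the cyclopentane by aldol addition; redox adjustments and acylation follow.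

Key step: step 8

Remark on faces: β is the face of the C4 methyl group, α the opposite face; the bicyclic compounds are cis-fused 5-7 systems (hydroazulenes) with the locants given above.

Assumption: Rh2(R-DOSP)4, dirhodium tetrakis[(R)-N-(4-dodecylbenzenesulfonyl)prolinate], is taken to show the same sense of induction with the 1,1-disubstituted silyloxyalkene of 9 as with simple terminal alkenes, which leads to (1R,2S)-14 and (4S)-15; if the opposite sense is found, Rh2(S-DOSP)4 is used and nothing else changes.

Step 1
Reactants: 1 pent-4-ynoic acid
Product: 3 N-methoxy-N-methylpent-4-ynamide, via acyl imidazole 2 (not isolated)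
Conditions: CDI (1.1 equiv), CH2Cl2, rt; then MeNHOMe·HCl (1.2 equiv), rt
Reagents that add atoms: N,O-dimethylhydroxylamine hydrochloride, CNOC.Cl
Why: Amide coupling through the acyl imidazolide: carbonyldiimidazole activates the acid with loss of CO2 and the hydroxylamine then displaces imidazole to give the Weinreb amide, the terminal alkyne being inert.

Step 2
Reactants: 3 N-methoxy-N-methylpent-4-ynamide, 4 acetyl chloride
Product: 6 (E)-N-methoxy-N,4-dimethyl-6-oxohept-4-enamide, via alkenylalane 5 (not isolated)
Conditions: AlMe3 (3 equiv), Cp2ZrCl2 (0.25 equiv), ClCH2CH2Cl, 0 °C to rt; volatiles removed; then THF, 4 (1.5 equiv), Pd(PPh3)4 (5 mol %), 0 °C to rt; cold dilute aq HCl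
Reagents that add atoms: trimethylaluminium, C[Al](C)C
Why: Negishi zirconium-catalysed methylalumination adds CH3 and Al syn across the terminal alkyne with aluminium on the terminal carbon, which fixes the E geometry, and the alkenyl-aluminium bond is then acylated with retention by palladium-catalysed cross-coupling with the acid chloride (oxidative addition to zerovalent palladium, transmetalation, reductive elimination); Weinreb amides tolerate AlMe3, as in their own preparation from esters.

Step 3
Reactants: 6 (E)-N-methoxy-N,4-dimethyl-6-oxohept-4-enamide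
Product: 7 (E)-6-(tert-butyldimethylsilyloxy)-N-methoxy-N,4-dimethylhepta-4,6-dienamide
Conditions: TBSOTf (1.2 equiv), Et3N (2 equiv), CH2Cl2, −78 to 0 °C
Reagents that add atoms: tert-butyldimethylsilyl trifluoromethanesulfonate, CC(C)(C)[Si](C)(C)OS(=O)(=O)C(F)(F)F
Why: Soft enolisation: the silyl triflate activates the enone oxygen and the amine removes a proton from the unhindered α'-methyl group at low temperature, which should give the cross-conjugated 2-silyloxydiene without touching the E alkene or the amide.

Step 4
Reactants: 7 (E)-6-(tert-butyldimethylsilyloxy)-N-methoxy-N,4-dimethylhepta-4,6-dienamide, 8 isopropylmagnesium chloride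
Product: 9 (E)-8-(tert-butyldimethylsilyloxy)-2,6-dimethylnona-6,8-dien-3-one
Conditions: 8 (1.5 equiv), THF, −20 to 0 °C; aq NH4Cl; chromatography on Et3N-washed silica
Reagents that add atoms: none
Why: Grignard addition to a Weinreb amide stops at the magnesium-chelated tetrahedral adduct, which releases the isopropyl ketone only on quench, so over-addition is excluded and the silyl dienol ether is a spectator.

Step 5
Reactants: 10 methyl acetoacetate
Product: 11 methyl 2-diazo-3-oxobutanoate
Conditions: 4-acetamidobenzenesulfonyl azide, Et3N, MeCN, 0 °C to rt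
Reagents that add atoms: 4-acetamidobenzenesulfonyl azide, CC(=O)Nc1ccc(cc1)S(=O)(=O)N=[N+]=[N-]
Why: Regitz diazo transfer from the sulfonyl azide to the doubly activated methylene group.

Step 6
Reactants: 11 methyl 2-diazo-3-oxobutanoate
Product: 12 methyl 2-diazo-3-hydroxybutanoate (racemic)
Conditions: NaBH4, MeOH, 0 °C
Reagents that add atoms: none
Why: Chemoselective borohydride reduction of the ketone beside the diazo ester; the carbinol centre is racemic and is erased in the next step.

Step 7
Reactants: 12 methyl 2-diazo-3-hydroxybutanoate
Product: 13 methyl 2-diazobut-3-enoate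
Conditions: POCl3, Et3N, CH2Cl2, 0 °C to rt; filtered through silica with pentane, kept cold, used the same day
Reagents that add atoms: none
Why: Dehydration by E2 elimination of the dichlorophosphate ester gives the vinyldiazoacetate, which is used at once because it slowly electrocyclises to a pyrazole.

Step 8
Reactants: 9 (E)-8-(tert-butyldimethylsilyloxy)-2,6-dimethylnona-6,8-dien-3-one, 13 methyl 2-diazobut-3-enoate
Product: 15 methyl (4S)-6-(tert-butyldimethylsilyloxy)-4-methyl-4-(4-methyl-3-oxopentyl)cyclohepta-1,5-diene-1-carboxylate, via divinylcyclopropane 14 (not isolated)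
Conditions: Rh2(R-DOSP)4 (1 mol %), hexanes, −78 °C, 13 (1.5 equiv) added over 2 h, then rt; 60 °C to finish the rearrangement
Reagents that add atoms: none
Why: The dirhodium carbenoid formed from 13 with loss of N2 transfers its carbon (C7) to the terminal silyloxy-substituted C8=C9 bond of 9 to give the cis-dialkenylcyclopropane 14, and a boat Cope rearrangement then cleaves the donor-acceptor bond C7-C9 and joins the vinyl terminus C5 to C4, so that C7-C8 and C4-C5 are the net new bonds. Its nearest precedent in type is the enantioselective cyclopropanation and divinylcyclopropane rearrangement sequence (formal (4+3) cycloaddition) of vinyl diazoacetates with 2-silyloxybutadienes and with dienes bearing a fully substituted terminus under chiral dirhodium prolinate catalysis. The three-membered ring closes by (2+1) carbene transfer, and the seven-membered ring C4 through C10 is produced by sigmatropic enlargement of that cyclopropane rather than by joining the two ends of a chain. The only stereocentre, C4, is controlled by the catalyst, which fixes the configuration of 14, and by the E geometry of C10=C4, which the boat transition state translates into the (4S) quaternary carbon. The step needs site selection, secured because the unhindered electron-rich 1,1-disubstituted enol ether outpaces the trisubstituted alkene, the ketone and the allylic C-H bonds, and it needs face selection together with a cis cyclopropane, for which the prolinate catalyst is used in a hydrocarbon solvent at low temperature, conditions that also disfavour attack at the vinylogous carbon of the carbenoid. Gentle heating should complete the Cope step, which is slowed by the C4 methyl group that points toward the cyclopropane CH2, and the limited excess of 13 guards against C-H insertion at the doubly allylic C8 of the product.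

Step 9
Reactants: 15 methyl (4S)-6-(tert-butyldimethylsilyloxy)-4-methyl-4-(4-methyl-3-oxopentyl)cyclohepta-1,5-diene-1-carboxylate
Product: 16 keto aldol (cis-fused hydroazulene; CO2CH3 on C7; C6=C7; 9-oxo; 1α-OH; 1β-isopropyl; 4β-methyl; 10β-H)
Conditions: TiCl4 (1.1 equiv), CH2Cl2, −78 to −40 °C; aq NaHCO3 added at −78 °C
Reagents that add atoms: none
Why: Intramolecular Mukaiyama aldol addition, a 5-exo-trig (enolexo) closure of the C10 enol silane onto the TiCl4-activated isopropyl ketone, forms C10-C1: the three-atom tether on the α face of C4 can reach only the α face of C10, so H10 ends β and the fusion is cis, and titanium bridging the new alkoxide and the C9 carbonyl places O1 on the side of C9 with the isopropyl group beside the small H10, which sets C1.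

Step 10
Reactants: 16 keto aldol
Product: 17 diol enoate (as 16 with 9β-OH and 9α-H in place of the ketone)
Conditions: Me4NBH(OAc)3 (5 equiv), MeCN/AcOH, −30 to 0 °C
Reagents that add atoms: none
Why: Evans-Saksena hydroxyl-directed reduction: the C1 hydroxyl exchanges onto boron and hydride is delivered within a six-membered array to the α face of the C9 carbonyl, giving the 9β-alcohol (external hydride would attack the open β face), while the enoate is inert to the triacetoxyborohydride.

Step 11
Reactants: 17 diol enoate
Product: 18 triol (as 17 with CH2OH on C7 in place of the ester)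
Conditions: i-Bu2AlH (5 equiv), CH2Cl2, −78 to 0 °C; aq potassium sodium tartrate work-up
Reagents that add atoms: none
Why: 1,2-Reduction of the conjugated ester by the aluminium hydride to the primary allylic alcohol; the two free hydroxyl groups only consume hydride.

Step 12
Reactants: 18 triol
Product: 20 diol with a C7 methyl group (C6=C7 trisubstituted alkene; 1α-OH; 9β-OH), via allylic mesylate 19 (not isolated)
Conditions: MsCl (1.05 equiv), Et3N, THF, −40 °C; then LiEt3BH (5 equiv), −40 to 0 °C
Reagents that add atoms: none
Why: Allylic deoxygenation in one flask: only the primary, unhindered hydroxyl is sulfonylated at −40 °C (the C9 hydroxyl is secondary and flanked by the congested fusion carbon, the C1 hydroxyl tertiary), and LiEt3BH then displaces the primary allylic mesylate by SN2 attack.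

Step 13
Reactants: 20 diol with a C7 methyl group
Product: 21 6β,7β-epoxide of 20 (7α-methyl; 6α-H)
Conditions: VO(acac)2 (5 mol %), t-BuOOH (1.5 equiv, in decane), CH2Cl2, 0 °C to rt
Reagents that add atoms: tert-butyl hydroperoxide, CC(C)(C)OO
Why: Vanadium-catalysed hydroxyl-directed epoxidation: the homoallylic C9 β-hydroxyl binds the vanadium alkyl peroxide and delivers oxygen to the β face of C6=C7, which is also the convex face of the cis-fused bicycle, and this sets C7 (oxygen β, methyl α).

Step 14
Reactants: 21 6β,7β-epoxide
Product: 24 triol (C5=C6; 7β-OH; 7α-methyl; 1α-OH; 1β-isopropyl; 4β-methyl; 9β-OH; 10β-H), via hydroxy selenide 22 (not isolated), via selenoxide 23 (not isolated)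
Conditions: PhSeSePh (0.6 equiv), NaBH4, EtOH, rt to 70 °C; then THF, NaHCO3, 30% H2O2, 0 °C to rt
Reagents that add atoms: none
Why: Epoxide to allylic alcohol transposition by selenoxide elimination: benzeneselenolate opens the epoxide by anti SN2 attack at the secondary C6, so the C7-O bond and its configuration are kept, and after oxidation the selenoxide undergoes syn elimination toward C5, the only carbon that offers a β-hydrogen, to give the C5=C6 alkene.

Step 15
Reactants: 25 4-acetoxybenzoic acid
Product: 26 4-acetoxybenzoyl chloride
Conditions: (COCl)2, DMF (cat.), CH2Cl2, 0 °C to rt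
Reagents that add atoms: oxalyl chloride, O=C(Cl)C(Cl)=O
Why: Acid chloride formation through the Vilsmeier-type chloroiminium species from DMF and oxalyl chloride; the aryl acetate is untouched.

Step 16
Reactants: 24 triol, 26 4-acetoxybenzoyl chloride
Product: 27 9β-(4-acetoxybenzoate) of 24
Conditions: 26 (1.3 equiv), Et3N, DMAP (0.2 equiv), CH2Cl2, 0 °C to rt
Reagents that add atoms: none
Why: DMAP-catalysed acylation (nucleophilic catalysis through the acylpyridinium ion) is selective for the only secondary hydroxyl, the tertiary C1 and C7 alcohols being too hindered, and it proceeds with retention at C9.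

Step 17
Reactants: 27 9β-(4-acetoxybenzoate)
Product: 28 CNP0280165.1, (3R,3aS,4S,6R,8aS)-3,6-dihydroxy-3-isopropyl-6,8a-dimethyl-1,2,3,3a,4,5,6,8a-octahydroazulen-4-yl 4-hydroxybenzoate
Conditions: NH3, MeOH, 0 °C
Reagents that add atoms: none
Why: Ammonolysis of the phenolic acetate, an activated aryl ester, should be far faster than attack on the hindered, electron-rich benzoate of the secondary alcohol, so only the acetyl group is removed.

Compound list
1 | pent-4-ynoic acid | C#CCCC(=O)O | starting material
2 | 1-(pent-4-ynoyl)imidazole | C#CCCC(=O)n1ccnc1 | intermediate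
3 | N-methoxy-N-methylpent-4-ynamide | C#CCCC(=O)N(C)OC | intermediate
4 | acetyl chloride | CC(Cl)=O | starting material
5 | (E)-5-(dimethylalumanyl)-N-methoxy-N,4-dimethylpent-4-enamide (Al and the C4 methyl cis) | C[Al](C)/C=C(\C)CCC(=O)N(C)OC | intermediate
6 | (E)-N-methoxy-N,4-dimethyl-6-oxohept-4-enamide | CC(=O)/C=C(\C)CCC(=O)N(C)OC | intermediate
7 | (E)-6-(tert-butyldimethylsilyloxy)-N-methoxy-N,4-dimethylhepta-4,6-dienamide | C=C(O[Si](C)(C)C(C)(C)C)/C=C(\C)CCC(=O)N(C)OC | intermediate
8 | isopropylmagnesium chloride | CC(C)[Mg]Cl | starting material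
9 | (E)-8-(tert-butyldimethylsilyloxy)-2,6-dimethylnona-6,8-dien-3-one | C=C(O[Si](C)(C)C(C)(C)C)/C=C(\C)CCC(=O)C(C)C | intermediate
10 | methyl acetoacetate | CC(=O)CC(=O)OC | starting material
11 | methyl 2-diazo-3-oxobutanoate | CC(=O)C(=[N+]=[N-])C(=O)OC | intermediate
12 | methyl 2-diazo-3-hydroxybutanoate (racemic) | CC(O)C(=[N+]=[N-])C(=O)OC | intermediate
13 | methyl 2-diazobut-3-enoate | C=CC(=[N+]=[N-])C(=O)OC | intermediate
14 | methyl (1R,2S)-2-(tert-butyldimethylsilyloxy)-2-[(E)-2,6-dimethyl-5-oxohept-1-en-1-yl]-1-vinylcyclopropane-1-carboxylate (the two alkenyl groups cis) | C=C[C@]1(C(=O)OC)C[C@]1(O[Si](C)(C)C(C)(C)C)/C=C(\C)CCC(=O)C(C)C | intermediate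
15 | methyl (4S)-6-(tert-butyldimethylsilyloxy)-4-methyl-4-(4-methyl-3-oxopentyl)cyclohepta-1,5-diene-1-carboxylate | CC(C)C(=O)CC[C@@]2(C)CC=C(C(=O)OC)CC(O[Si](C)(C)C(C)(C)C)=C2 | intermediate
16 | keto aldol: cis-fused hydroazulene; CO2CH3 on C7; C6=C7; 9-oxo; 1α-OH; 1β-isopropyl; 4β-methyl; 10β-H | CC(C)[C@]1(O)CC[C@@]2(C)CC=C(C(=O)OC)CC(=O)[C@@H]12 | intermediate
17 | diol enoate: as 16 with 9β-OH | CC(C)[C@]1(O)CC[C@@]2(C)CC=C(C(=O)OC)C[C@H](O)[C@@H]12 | intermediate
18 | triol: as 17 with CH2OH on C7 | CC(C)[C@]1(O)CC[C@@]2(C)CC=C(CO)C[C@H](O)[C@@H]12 | intermediate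
19 | allylic mesylate: as 18 with CH2OSO2CH3 on C7 | CC(C)[C@]1(O)CC[C@@]2(C)CC=C(COS(C)(=O)=O)C[C@H](O)[C@@H]12 | intermediate
20 | diol: CH3 on C7; C6=C7; 1α-OH; 1β-isopropyl; 4β-methyl; 9β-OH; 10β-H | CC(C)[C@]1(O)CC[C@@]2(C)CC=C(C)C[C@H](O)[C@@H]12 | intermediate
21 | 6β,7β-epoxide of 20 (7α-methyl) | CC(C)[C@]1(O)CC[C@@]2(C)C[C@@H]3O[C@]3(C)C[C@H](O)[C@@H]12 | intermediate
22 | hydroxy selenide: 6α-SePh; 7β-OH; 7α-methyl; 1α-OH; 9β-OH | CC(C)[C@]1(O)CC[C@@]2(C)C[C@@H]([Se]c3ccccc3)[C@](C)(O)C[C@H](O)[C@@H]12 | intermediate
23 | selenoxide of 22 (both configurations at selenium) | CC(C)[C@]1(O)CC[C@@]2(C)C[C@@H]([Se](=O)c3ccccc3)[C@](C)(O)C[C@H](O)[C@@H]12 | intermediate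
24 | triol: C5=C6; 7β-OH; 7α-methyl; 1α-OH; 1β-isopropyl; 4β-methyl; 9β-OH; 10β-H | CC(C)[C@]1(O)CC[C@@]2(C)C=C[C@](C)(O)C[C@H](O)[C@@H]12 | intermediate
25 | 4-acetoxybenzoic acid | CC(=O)Oc1ccc(cc1)C(=O)O | starting material
26 | 4-acetoxybenzoyl chloride | CC(=O)Oc1ccc(cc1)C(Cl)=O | intermediate
27 | 9β-(4-acetoxybenzoate) of 24 | CC(C)[C@]1(O)CC[C@@]2(C)C=C[C@](C)(O)C[C@H](OC(=O)c3ccc(OC(C)=O)cc3)[C@@H]12 | intermediate
28 | CNP0280165.1, (3R,3aS,4S,6R,8aS)-3,6-dihydroxy-3-isopropyl-6,8a-dimethyl-1,2,3,3a,4,5,6,8a-octahydroazulen-4-yl 4-hydroxybenzoate | CC(C)[C@]1(O)CC[C@@]2(C)C=C[C@](C)(O)C[C@H](OC(=O)c3ccc(O)cc3)[C@@H]12 | target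

Total step count: 17 steps. Longest linear sequence: 13 steps (1 to 28 through steps 1 to 4, 8 to 14, 16 and 17).

Steps most likely to fail

Step 8. The carbene transfer may discriminate the faces of the 1,1-disubstituted enol ether less well than it does with monosubstituted alkenes. Part of the material may also pass through the trans-cyclopropane, which can reach the cycloheptadiene only by reversible opening of the C7-C9 bond and so loses the stereochemical information. The carbenoid may further be attacked at its vinyl terminus. The fallback sets out from 9 and 13 and gives up catalyst control: the tandem reaction is run with achiral Rh2(O2CC7H15)4 (dirhodium tetraoctanoate) in refluxing hexanes to give racemic cycloheptadiene F1. The enantiomers are then separated by preparative supercritical-fluid chromatography on a polysaccharide-based chiral stationary phase. The (4S) enantiomer is 15, where the route resumes.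

Step 9. The Lewis acid may strip the silyl group without C-C bond formation, dehydrate or reopen the tertiary aldol, move the C6=C7 bond into conjugation with the C9 ketone, or the closure may give the C1 epimer. The fallback sets out from 15 and replaces the Lewis-acid aldol by a metal-enolate aldol under neutral conditions. NBS in THF at −78 °C converts the enol silane regiospecifically into the C10 bromo ketone F2 (both C10 epimers). SmI2 (2.2 equiv, THF, −78 °C) then generates the samarium enolate at C10, which adds to the isopropyl ketone in a Reformatsky-type cyclisation through a chelated transition state; this should give the same cis-fused, O1/C9-syn aldol and returns to the route at 16.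

Step 2. The acyl transfer to the alkenylalane may stall, or be overtaken by methyl transfer from residual aluminium species to the acid chloride or by attack on the amide. The fallback sets out from 3 and separates the two events. Alane 5 is made as before and quenched with I2 to give the isolable (E)-vinyl iodide F3. Stille coupling with tributyl(1-ethoxyvinyl)stannane (Pd(PPh3)4, CuI, DMF) gives the ethoxydiene F4, whose enol ether is hydrolysed with dilute aqueous HCl in THF; this returns to the route at enone 6.

Further compounds
F1 | step 8 | racemic methyl 6-(tert-butyldimethylsilyloxy)-4-methyl-4-(4-methyl-3-oxopentyl)cyclohepta-1,5-diene-1-carboxylate | CC(C)C(=O)CC[C@@]1(C)CC=C(C(=O)OC)CC(O[Si](C)(C)C(C)(C)C)=C1.CC(C)C(=O)CC[C@]1(C)CC=C(C(=O)OC)CC(O[Si](C)(C)C(C)(C)C)=C1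
F2 | step 9 | methyl (4S)-5-bromo-4-methyl-4-(4-methyl-3-oxopentyl)-6-oxocyclohept-1-ene-1-carboxylate (both C5 epimers) | CC(C)C(=O)CC[C@@]1(C)CC=C(C(=O)OC)CC(=O)C1Br
F3 | step 2 | (E)-5-iodo-N-methoxy-N,4-dimethylpent-4-enamide | I/C=C(\C)CCC(=O)N(C)OC
F4 | step 2 | (E)-6-ethoxy-N-methoxy-N,4-dimethylhepta-4,6-dienamide | C=C(OCC)/C=C(\C)CCC(=O)N(C)OC
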